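**Assumption:** Broussonol D (8,5'-diprenylquercetin, C25H26O7) has no stereocentres and no stereogenic alkenes, so it is a single achiral compound and no stereocontrol is needed.

## Retrosynthetic overview

1. Target 16 ⇐ one-pot acid removal of four MOM ethers and one tert-butyl ether from protected flavonol 15.
2. 15 ⇐ Rh(III)-catalysed formyl C–H activation and oxidative [4+2] annulation of salicylaldehyde 6 (A ring) with aryl tert-butyl ynol ether 14 (B ring plus C2, C3, O3). This forms C4–C3 and O1–C2.
3. 6 ⇐ resorcinol: MOM protection, Ir C–H borylation/oxidation (third oxygen), ortho C-prenylation, ortho formylation.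
4. 14 ⇐ catechol: MOM protection, directed ortho-metalation/prenylation, Ir C–H borylation, iodination, Negishi alkynylation with t-BuO–C≡C–ZnCl (from trichloroethylene and KOt-Bu).
5. Ring order: A and B rings come intact from resorcinol and catechol; the pyranone C ring is formed last, in the convergent annulation.

## Route

### A-ring fragment

**Step 1**
Reactants: 1, resorcinol
Product: 2, 1,3-bis(methoxymethoxy)benzene
Conditions: MOMCl, i-Pr2NEt, CH2Cl2, 0 °C → rt
Reagents that add atoms: chloromethyl methyl ether, COCCl
Why: Phenol O-alkylation (MOM acetal protection); MOM survives the organolithium, Ir, Cu, Pd and Rh steps and is removed with mild acid at the end.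

**Step 2**
Reactants: 2, 1,3-bis(methoxymethoxy)benzene
Product: 3, 3,5-bis(methoxymethoxy)phenol
Conditions: [Ir(OMe)(cod)]2 (1.5 mol%), dtbpy (3 mol%), B2pin2, THF, 80 °C; then 3 M NaOH, 30% H2O2, 0 °C → rt (one pot)
Reagents that add atoms: hydrogen peroxide, OO (B2pin2 is only transient)
Why: Sterically controlled Ir-catalysed aromatic C–H borylation occurs at C5, the only C–H with no ortho substituent, and in-situ boronate oxidation gives the phenol (one-pot C–H borylation/oxidation).

**Step 3**
Reactants: 3, 3,5-bis(methoxymethoxy)phenol; 4, prenyl bromide (1-bromo-3-methylbut-2-ene)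
Product: 5, 3,5-bis(methoxymethoxy)-2-(3-methylbut-2-en-1-yl)phenol
Conditions: NaH (1.05 eq), PhMe, 0 °C; then 4 (1.0 eq), rt
Reagents that add atoms: none (prenyl comes from reactant 4)
Why: C-alkylation of a sodium phenoxide tight ion pair in a non-polar solvent goes ortho by SN2; the two ortho sites are equivalent and the para site is shielded by two OMOM groups.

**Step 4**
Reactants: 5, 3,5-bis(methoxymethoxy)-2-(3-methylbut-2-en-1-yl)phenol
Product: 6, 2-hydroxy-4,6-bis(methoxymethoxy)-3-(3-methylbut-2-en-1-yl)benzaldehyde
Conditions: MgCl2, Et3N, (CH2O)n, MeCN, 75 °C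
Reagents that add atoms: paraformaldehyde, C=O
Why: Mg-phenoxide-mediated ortho-specific formylation (Casnati–Skattebøl) can only occur at the one remaining ortho position, so OH is flanked by prenyl and CHO; the basic conditions leave MOM and prenyl intact.

### B-ring fragment

**Step 5**
Reactants: 7, catechol
Product: 8, 1,2-bis(methoxymethoxy)benzene
Conditions: NaH, MOMCl, DMF, 0 °C → rt
Reagents that add atoms: chloromethyl methyl ether, COCCl
Why: Phenol O-alkylation (MOM protection), which also installs the directing group for the next step.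

**Step 6**
Reactants: 8, 1,2-bis(methoxymethoxy)benzene; 4, prenyl bromide
Product: 9, 1,2-bis(methoxymethoxy)-3-(3-methylbut-2-en-1-yl)benzene
Conditions: n-BuLi, TMEDA, THF, 0 °C; CuBr·SMe2, −40 °C; then 4, −40 °C → rt
Reagents that add atoms: none (prenyl comes from reactant 4)
Why: OMOM-directed ortho-lithiation (the two ortho sites are equivalent) followed by Cu-mediated SN2 allylation gives the linear prenyl arene.

**Step 7**
Reactants: 9, 1,2-bis(methoxymethoxy)-3-(3-methylbut-2-en-1-yl)benzene
Product: 10, 2-[3,4-bis(methoxymethoxy)-5-(3-methylbut-2-en-1-yl)phenyl]-4,4,5,5-tetramethyl-1,3,2-dioxaborolane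
Conditions: [Ir(OMe)(cod)]2 (1.5 mol%), dtbpy (3 mol%), B2pin2 (1.0 eq), MTBE, 60 °C
Reagents that add atoms: bis(pinacolato)diboron, CC1(C)OB(OC1(C)C)B1OC(C)(C)C(C)(C)O1
Why: Ir-catalysed C–H borylation is sterically directed to C5, the only ring C–H without an ortho substituent; the hindered trisubstituted alkene is not expected to hydroborate under these conditions.

**Step 8**
Reactants: 10, aryl pinacol boronate
Product: 11, 5-iodo-1,2-bis(methoxymethoxy)-3-(3-methylbut-2-en-1-yl)benzene
Conditions: CuI (10 mol%), 1,10-phenanthroline (20 mol%), KI (1.5 eq), MeOH/H2O 4:1, air, 80 °C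
Reagents that add atoms: potassium iodide, [K+].[I-]
Why: Cu-mediated oxidative ipso-iodination of an aryl boronate (Chan–Lam-type halogenation) uses nucleophilic iodide and no I+ source, so the prenyl alkene and MOM ethers are untouched.

### Ynol ether reagent and fragment union

**Step 9**
Reactants: 12, trichloroethylene
Product: 13, (E)-1-(tert-butoxy)-1,2-dichloroethene
Conditions: KOt-Bu (1.1 eq), THF, −50 °C → rt
Reagents that add atoms: potassium tert-butoxide, CC(C)(C)[O-].[K+]
Why: Base-induced dehydrochlorination to dichloroacetylene (kept in solution) and trans-addition of tert-butoxide give the dichlorovinyl ether (Greene ynol ether synthesis, first stage).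

**Step 10**
Reactants: 11, aryl iodide; 13, (E)-1-(tert-butoxy)-1,2-dichloroethene
Product: 14, 5-(tert-butoxyethynyl)-1,2-bis(methoxymethoxy)-3-(3-methylbut-2-en-1-yl)benzene
Conditions: 13 (1.5 eq), n-BuLi (3.1 eq), THF, −78 → −40 °C; ZnCl2, −40 → 0 °C; then 11, Pd(PPh3)4 (5 mol%), THF, rt; purify on Et3N-deactivated silica
Reagents that add atoms: none
Why: Elimination and Cl–Li exchange give lithium tert-butoxyacetylide, which after transmetalation to zinc undergoes Pd-catalysed Negishi alkynylation at room temperature, well below the retro-ene temperature of tert-butyl ynol ethers.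

**Step 11**
Reactants: 6, salicylaldehyde; 14, aryl tert-butyl ynol ether
Product: 15, 3-(tert-butoxy)-2-[3,4-bis(methoxymethoxy)-5-(3-methylbut-2-en-1-yl)phenyl]-5,7-bis(methoxymethoxy)-8-(3-methylbut-2-en-1-yl)-4H-chromen-4-one
Conditions: [Cp*RhCl2]2 (2.5 mol%), anhydrous Cu(OAc)2 (2.2 eq), CsOAc (1 eq), 4 Å MS, DCE, 40 °C, slow addition of 14 (1.3 eq)
Reagents that add atoms: none
Why: Proposed new method: Rh(III)-catalysed oxidative [4+2] annulation of a salicylaldehyde with an aryl ynol ether. Phenoxide-directed, acetate-assisted cleavage of the formyl C–H gives a five-membered acyl-rhodacycle; the polarised ynol ether (Ar–C(δ−)≡C(δ+)–Ot-Bu) inserts into Rh–C(acyl) so the acyl carbon bonds to the electrophilic O-bearing carbon (C3–Ot-Bu) and Rh sits on the aryl-bearing carbon (also the usual preference for aryl alkynes); C–O reductive elimination closes the pyranone (O1–C2) and Cu(II) reoxidises Rh(I). The closest known reaction type is the Rh-catalysed oxidative annulation of salicylaldehydes with internal dialkyl or diaryl alkynes to 2,3-disubstituted chromones, which to my knowledge has not been shown with ynol ethers or used to make 3-oxygenated flavones. Running at 40 °C keeps 14 below its retro-ene temperature (about 80–90 °C).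

**Step 12**
Reactants: 15, protected flavonol
Product: 16, Broussonol D (3,5,7-trihydroxy-2-[3,4-dihydroxy-5-(3-methylbut-2-en-1-yl)phenyl]-8-(3-methylbut-2-en-1-yl)-4H-chromen-4-one)
Conditions: 3 M aq HCl/MeOH (1:4), 50 °C, Ar
Reagents that add atoms: none
Why: Acid-catalysed acetal hydrolysis removes the four MOM groups and SN1 cleavage (t-Bu+ trapped by MeOH) removes the tert-butyl ether, which is activated by the protonated, chelating C4 carbonyl; HCl/MeOH is the standard MOM removal for prenylated flavonoids.

## Compound list

1 | resorcinol | Oc1cccc(O)c1 | starting material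
2 | 1,3-bis(methoxymethoxy)benzene | COCOc1cccc(OCOC)c1 | intermediate
3 | 3,5-bis(methoxymethoxy)phenol | COCOc1cc(O)cc(OCOC)c1 | intermediate
4 | prenyl bromide (1-bromo-3-methylbut-2-ene) | CC(C)=CCBr | starting material
5 | 3,5-bis(methoxymethoxy)-2-(3-methylbut-2-en-1-yl)phenol | CC(C)=CCc1c(O)cc(OCOC)cc1OCOC | intermediate
6 | 2-hydroxy-4,6-bis(methoxymethoxy)-3-(3-methylbut-2-en-1-yl)benzaldehyde | CC(C)=CCc1c(O)c(C=O)c(OCOC)cc1OCOC | intermediate
7 | catechol | Oc1ccccc1O | starting material
8 | 1,2-bis(methoxymethoxy)benzene | COCOc1ccccc1OCOC | intermediate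
9 | 1,2-bis(methoxymethoxy)-3-(3-methylbut-2-en-1-yl)benzene | CC(C)=CCc1cccc(OCOC)c1OCOC | intermediate
10 | 2-[3,4-bis(methoxymethoxy)-5-(3-methylbut-2-en-1-yl)phenyl]-4,4,5,5-tetramethyl-1,3,2-dioxaborolane | CC(C)=CCc1cc(B2OC(C)(C)C(C)(C)O2)cc(OCOC)c1OCOC | intermediate
11 | 5-iodo-1,2-bis(methoxymethoxy)-3-(3-methylbut-2-en-1-yl)benzene | CC(C)=CCc1cc(I)cc(OCOC)c1OCOC | intermediate
12 | trichloroethylene | ClC=C(Cl)Cl | starting material
13 | (E)-1-(tert-butoxy)-1,2-dichloroethene | Cl/C=C(/Cl)OC(C)(C)C | intermediate
14 | 5-(tert-butoxyethynyl)-1,2-bis(methoxymethoxy)-3-(3-methylbut-2-en-1-yl)benzene | CC(C)=CCc1cc(C#COC(C)(C)C)cc(OCOC)c1OCOC | intermediate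
15 | 3-(tert-butoxy)-2-[3,4-bis(methoxymethoxy)-5-(3-methylbut-2-en-1-yl)phenyl]-5,7-bis(methoxymethoxy)-8-(3-methylbut-2-en-1-yl)-4H-chromen-4-one | CC(C)=CCc1cc(-c2oc3c(CC=C(C)C)c(OCOC)cc(OCOC)c3c(=O)c2OC(C)(C)C)cc(OCOC)c1OCOC | intermediate
16 | Broussonol D | CC(C)=CCc1cc(-c2oc3c(CC=C(C)C)c(O)cc(O)c3c(=O)c2O)cc(O)c1O | target

## Summary

**Total steps:** 12.

**Longest linear sequence:** 7 steps (catechol 7 → 8 → 9 → 10 → 11 → 14 → 15 → 16; steps 5, 6, 7, 8, 10, 11, 12). The resorcinol branch is 6 steps to the target and the ynol ether branch is 4.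

**Steps most likely to fail**

1. **Step 11 (proposed Rh(III) salicylaldehyde/ynol ether annulation).** Risks are acetic acid addition to, or hydration or isobutene loss from, the ynol ether, and wrong-way insertion. Fallback with known chemistry: convert iodide 11 to the aroyl sulfoxonium ylide (Pd-catalysed methoxycarbonylation, then Me3S(O)I/KOt-Bu). Couple it with 6 by the established Rh(III) salicylaldehyde/sulfoxonium ylide annulation to give the flavone. Then install 3-OH by C3 lithiation (LDA, −78 °C), B(OMe)3 and H2O2, which does not epoxidise the prenyl groups, and deprotect.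

2. **Step 3 (ortho C-prenylation of phenol 3).** Risks are O-alkylation, para and double alkylation, and moderate yield. Fallback with full regiocontrol:
   - Prenylate 2 at C2 by directed ortho-lithiation (between the two OMOM groups).
   - Ir borylation/oxidation gives 3,5-bis(methoxymethoxy)-4-prenylphenol.
   - Mg-mediated ortho formylation, then TBS protection of the phenol.
   - Chelation-assisted removal (MgBr2·OEt2) of the MOM group ortho to CHO gives the analogue of 6 with 6-OTBS.

3. **Step 12 (global acid deprotection).** Risks are slow tert-butyl cleavage and acid-induced cyclisation of the prenyl groups onto the neighbouring 7-OH and 4'-OH to give chromans. Fallback: switch to a fluoride-labile protecting set. Use SEM ethers in place of MOM (same directing and stability profile) and the 2-(trimethylsilyl)ethyl ynol ether (from 2-(trimethylsilyl)ethanol, KH and trichloroethylene). The final unmasking is then done with TBAF or CsF and no protic acid.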